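Ring A of the target (C3a–C4–C5–C6–C7–C7a, benzofuran numbering) is a blocked cyclohexa-2,4-dienone: quaternary C5 (OMe, allyl) cannot aromatise, C6 is a ketone and O1–C7a=C7 makes it a vinylogous ester. It is cut into a 3-oxy-vinylketene (C6=C7–C7a=C3a, carried by the preformed trans-dihydrofuran) and the C4=C5 enamine of 2-methoxypent-4-enal. In one operation the enamine carbon C5 acylates C6, the iminium carbon C4 is captured by C3a, and loss of the amine gives the dienone, so that C5–C6, C3a=C4 and the C5 stereocentre arise together. The precursors are an E/Z mixture of a (tetrahydrofuran-2-ylidene)acetate salt, both isomers converging, and a C2-symmetric chiral enamine whose amine is expelled.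

Key step: step 9

Assumption: (2R,5R)-2,5-dimethylpyrrolidine and the (R)-configured binaphthyl phosphoric acid of step 1 are taken as purchased reagents, and the sense of induction in steps 1 and 9 is the one predicted by the models stated there.

Step 1
Reactants: 1 3,4-dimethoxybenzaldehyde; 2 2-[(2E)-but-2-en-1-yl]-4,4,5,5-tetramethyl-1,3,2-dioxaborolane
Product: 3 (1R,2R)-1-(3,4-dimethoxyphenyl)-2-methylbut-3-en-1-ol
Conditions: (R)-3,3'-bis(2,4,6-triisopropylphenyl)-1,1'-binaphthyl-2,2'-diyl hydrogen phosphate (5 mol %), toluene, −30 °C; aqueous work-up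
Reagents that add atoms: none
Why: Chiral-phosphoric-acid-catalysed crotylboration through a closed chair (Zimmerman–Traxler) transition state turns the (E)-crotyl geometry into the anti relationship, and the (R)-acid should direct addition to the re face of the aldehyde, setting the carbinol carbon (future C2) as R and the methyl-bearing carbon (future C3) as R.

Step 2
Reactants: 3 (1R,2R)-1-(3,4-dimethoxyphenyl)-2-methylbut-3-en-1-ol
Product: 4 (1R,2R)-1-(3,4-dimethoxyphenyl)-2-methylbutane-1,4-diol
Conditions: 9-BBN (2.2 equiv), THF, 0 °C to rt; then NaOH, H2O2, 0 °C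
Reagents that add atoms: hydrogen peroxide, OO
Why: Hydroboration–oxidation with the bulky borane places boron, and then oxygen, on the terminal alkene carbon and does not touch either stereocentre.

Step 3
Reactants: 4 (1R,2R)-1-(3,4-dimethoxyphenyl)-2-methylbutane-1,4-diol
Product: 5 (4R,5R)-5-(3,4-dimethoxyphenyl)-4-methyloxolan-2-one
Conditions: TEMPO (10 mol %), PhI(OAc)2 (2.5 equiv), CH2Cl2, rt
Reagents that add atoms: none
Why: Oxoammonium oxidation is selective for the primary alcohol, the aldehyde closes to the lactol with the benzylic hydroxyl and is oxidised on to the γ-lactone (oxidative lactonisation) without affecting C4 or C5.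

Step 4
Reactants: 5 (4R,5R)-5-(3,4-dimethoxyphenyl)-4-methyloxolan-2-one; 6 methyl acetate
Product: 8 methyl 2-[(4R,5R)-5-(3,4-dimethoxyphenyl)-4-methyloxolan-2-ylidene]acetate (E/Z mixture), via lactol 7 (not isolated)
Conditions: LiN(iPr)2, 6 (2.5 equiv), THF, −78 °C, then 5; AcOH quench; crude 7, pyridinium p-toluenesulfonate (cat.), 4 Å molecular sieves, toluene, 50 °C
Reagents that add atoms: none
Why: Claisen-type addition of the lithium enolate of methyl acetate to the lactone carbonyl stops at hemiketal 7, and acid-catalysed dehydration gives the conjugated exocyclic vinylogous carbonate; its E/Z ratio is immaterial because both isomers later give the same vinylketene.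

Step 5
Reactants: 8 methyl 2-[(4R,5R)-5-(3,4-dimethoxyphenyl)-4-methyloxolan-2-ylidene]acetate
Product: 9 potassium 2-[(4R,5R)-5-(3,4-dimethoxyphenyl)-4-methyloxolan-2-ylidene]acetate (E/Z mixture)
Conditions: KOSiMe3 (1.1 equiv), THF, rt to 40 °C; salt collected and dried under vacuum
Reagents that add atoms: potassium trimethylsilanolate, C[Si](C)(C)[O-].[K+]
Why: Anhydrous silanolate cleavage of the methyl ester delivers the dry carboxylate directly, which avoids the free β-alkoxyacrylic acid and any protonation of the enol ether.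

Step 6
Reactants: 10 methyl 2-methoxyacetate; 11 allyl bromide
Product: 12 methyl 2-methoxypent-4-enoate (racemic)
Conditions: LiN(iPr)2, THF, −78 °C; then 11, −78 °C to 0 °C
Reagents that add atoms: none
Why: Ester enolate alkylation (SN2 C-allylation of the lithium enolate of the α-methoxy ester); the stereocentre formed is racemic and is erased at the enamine stage.

Step 7
Reactants: 12 methyl 2-methoxypent-4-enoate
Product: 13 2-methoxypent-4-enal (racemic)
Conditions: iBu2AlH (1.05 equiv), CH2Cl2, −78 °C; aqueous potassium sodium tartrate; careful concentration (volatile), kept in solution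
Reagents that add atoms: none
Why: Partial ester reduction stops at the aldehyde because the α-methoxy group stabilises the chelated tetrahedral aluminium hemiacetal until work-up.

Step 8
Reactants: 13 2-methoxypent-4-enal; 14 (2R,5R)-2,5-dimethylpyrrolidine
Product: 15 (2R,5R)-1-[(1Z)-2-methoxypenta-1,4-dien-1-yl]-2,5-dimethylpyrrolidine
Conditions: 4 Å molecular sieves, Et2O, 0 °C to rt; filtered, concentrated, used crude
Reagents that add atoms: none
Why: Condensation of the aldehyde with the secondary amine (Stork enamine formation) can give only this regioisomer, and allylic strain against the 2,5-dimethylpyrrolidine should place the smaller methoxy group cis to nitrogen ((Z)-isomer) under the equilibrating conditions.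

Step 9
Reactants: 9 potassium 2-[(4R,5R)-5-(3,4-dimethoxyphenyl)-4-methyloxolan-2-ylidene]acetate; 15 (2R,5R)-1-[(1Z)-2-methoxypenta-1,4-dien-1-yl]-2,5-dimethylpyrrolidine
Product: 19 (2R,3R,5S)-2-(3,4-dimethoxyphenyl)-5-methoxy-3-methyl-5-(prop-2-en-1-yl)-2,3-dihydro-1-benzofuran-6(5H)-one, via acid chloride 16 (not isolated), via vinylketene 17 (not isolated), via aminoenone 18 (not isolated)
Conditions: 9, (COCl)2 (1.0 equiv), DMF (cat.), CH2Cl2, 0 °C; this solution added slowly to 15 (1.3 equiv), Et3N (2.5 equiv), CH2Cl2, −40 °C to 0 °C; then AcOH/NaOAc buffer, rt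
Reagents that add atoms: none
Why: Et3N removes HCl from 16 through the ring CH2 (γ) to give vinylketene 17 (both alkene isomers of 9 converge), its ketene carbon C6 is attacked by the enamine β-carbon C5 of 15 (Stork-type C-acylation), the iminium carbon C4 of the resulting zwitterion is captured by the dienolate γ-carbon C3a (vinylogous Mannich closure) to give 18, and vinylogous E1cB loss of the amine installs C3a=C4. The closest known reaction type is the stepwise [4+2] annulation of vinylketenes, made from α,β-unsaturated acid chlorides and Et3N, with aldehyde enamines, which gives cyclohexa-2,4-dienones after deamination. Only ring A is closed, by C-acylation and then a 6-(enolendo)-exo-trig Mannich closure; a [2+2] aminocyclobutanone formed by closure at C7 is a reversible reservoir that re-opens to the zwitterion and drains into the six-membered ring because amine loss is irreversible. C5 is the one new stereocentre that survives and is set in the C5–C6 bond formation by the C2-symmetric (2R,5R)-pyrrolidine: in the (Z)-enamine the pseudoaxial methyl on the ring carbon syn to the double bond shields one face, C6 should add to the other to give 5S, and the centres formed at C3a and C4 in 18 are erased on elimination. The step needs γ- over α-closure (secured by the O1 enol-ether activation of C3a and by six- over four-membered ring formation), C- over N-acylation (tertiary enamine), and survival of the product (low temperature suppresses Cope and retro-Claisen shifts of the allyl group, and the hindered amine does not add to the vinylogous ester).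

Compound list
1 | 3,4-dimethoxybenzaldehyde | O=Cc1ccc(OC)c(OC)c1 | starting material
2 | 2-[(2E)-but-2-en-1-yl]-4,4,5,5-tetramethyl-1,3,2-dioxaborolane | C/C=C/CB1OC(C)(C)C(C)(C)O1 | starting material
3 | (1R,2R)-1-(3,4-dimethoxyphenyl)-2-methylbut-3-en-1-ol | O[C@@H](c1ccc(OC)c(OC)c1)[C@@H](C=C)C | intermediate
4 | (1R,2R)-1-(3,4-dimethoxyphenyl)-2-methylbutane-1,4-diol | O[C@@H](c1ccc(OC)c(OC)c1)[C@@H](CCO)C | intermediate
5 | (4R,5R)-5-(3,4-dimethoxyphenyl)-4-methyloxolan-2-one | O=C1O[C@@H](c2ccc(OC)c(OC)c2)[C@@H](C1)C | intermediate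
6 | methyl acetate | COC(C)=O | starting material
7 | methyl 2-[(4R,5R)-5-(3,4-dimethoxyphenyl)-2-hydroxy-4-methyloxolan-2-yl]acetate (anomer mixture, not isolated) | COC(=O)CC1(O)O[C@@H](c2ccc(OC)c(OC)c2)[C@@H](C1)C | intermediate
8 | methyl 2-[(4R,5R)-5-(3,4-dimethoxyphenyl)-4-methyloxolan-2-ylidene]acetate (E/Z mixture) | COC(=O)C=C1O[C@@H](c2ccc(OC)c(OC)c2)[C@@H](C1)C | intermediate
9 | potassium 2-[(4R,5R)-5-(3,4-dimethoxyphenyl)-4-methyloxolan-2-ylidene]acetate (E/Z mixture) | [K+].[O-]C(=O)C=C1O[C@@H](c2ccc(OC)c(OC)c2)[C@@H](C1)C | intermediate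
10 | methyl 2-methoxyacetate | COCC(=O)OC | starting material
11 | allyl bromide (3-bromoprop-1-ene) | C=CCBr | starting material
12 | methyl 2-methoxypent-4-enoate (racemic) | COC(=O)C(OC)CC=C | intermediate
13 | 2-methoxypent-4-enal (racemic) | O=CC(OC)CC=C | intermediate
14 | (2R,5R)-2,5-dimethylpyrrolidine | C[C@@H]1CC[C@@H](C)N1 | starting material
15 | (2R,5R)-1-[(1Z)-2-methoxypenta-1,4-dien-1-yl]-2,5-dimethylpyrrolidine | C=CC/C(OC)=C/N1[C@H](C)CC[C@H]1C | intermediate
16 | 2-[(4R,5R)-5-(3,4-dimethoxyphenyl)-4-methyloxolan-2-ylidene]acetyl chloride (not isolated) | O=C(Cl)C=C1O[C@@H](c2ccc(OC)c(OC)c2)[C@@H](C1)C | intermediate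
17 | 2-[(4R,5R)-5-(3,4-dimethoxyphenyl)-4-methyl-4,5-dihydrofuran-2-yl]ethen-1-one (vinylketene, not isolated) | O=C=CC1=C[C@@H](C)[C@H](c2ccc(OC)c(OC)c2)O1 | intermediate
18 | (2R,3R,5S)-2-(3,4-dimethoxyphenyl)-4-[(2R,5R)-2,5-dimethylpyrrolidin-1-yl]-5-methoxy-3-methyl-5-(prop-2-en-1-yl)-3,3a,4,5-tetrahydro-1-benzofuran-6(2H)-one (mixture at C3a and C4, not isolated) | C=CC[C@]1(OC)C(N2[C@H](C)CC[C@H]2C)C2C(=CC1=O)O[C@@H](c1ccc(OC)c(OC)c1)[C@@H]2C | intermediate
19 | (2R,3R,5S)-2-(3,4-dimethoxyphenyl)-5-methoxy-3-methyl-5-(prop-2-en-1-yl)-2,3-dihydro-1-benzofuran-6(5H)-one | C=CC[C@]1(OC)C=C2C(=CC1=O)O[C@@H](c1ccc(OC)c(OC)c1)[C@@H]2C | target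

Total step count: 9. Longest linear sequence: 6 steps (steps 1, 2, 3, 4, 5, 9); steps 6 to 8 build the enamine separately.

Steps most likely to fail

Step 9. What may go wrong: the zwitterion may close at C7 to a cyclobutanone that does not re-open, the ketene may oligomerise, or facial discrimination at C5 may be weak (for instance through a mixed enamine geometry), so that the C5 epimer forms alongside. The fallback is stepwise and sets out from ester 8 and aldehyde 13. LiN(iPr)2 (THF, −78 °C) deprotonates 8 at the ring CH2 and the dienolate adds through that carbon to 13; the alkoxide lactonises on warming to (2R,3R)-2-(3,4-dimethoxyphenyl)-4-(1-methoxybut-3-en-1-yl)-3-methyl-2,3,3a,4-tetrahydro-6H-furo[3,2-c]pyran-6-one F1. KOtBu opens F1 by E1cB elimination and acidification gives 2-[(4R,5R)-5-(3,4-dimethoxyphenyl)-3-(2-methoxypent-4-en-1-ylidene)-4-methyloxolan-2-ylidene]acetic acid F2. Treatment with 1-chloro-N,N,2-trimethylprop-1-en-1-amine and then Et3N (CH2Cl2, −20 °C to rt) should give, by 1,6-dehydrochlorination, the dienylketene 2-[(4R,5R)-5-(3,4-dimethoxyphenyl)-3-(2-methoxypenta-1,4-dien-1-yl)-4-methyl-4,5-dihydrofuran-2-yl]ethen-1-one F3. This should close by thermal 6π-electrocyclisation to the dienone as a mixture of 19 and its C5 epimer (2R,3R,5R)-2-(3,4-dimethoxyphenyl)-5-methoxy-3-methyl-5-(prop-2-en-1-yl)-2,3-dihydro-1-benzofuran-6(5H)-one F4. The two are separated by chromatography and the route is rejoined at 19.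

Step 8. What may go wrong: slow condensation of the hindered amine with the α-branched, volatile aldehyde, and self-aldolisation of 13. The fallback sets out from ester 12 and by-passes the aldehyde. AlMe3-mediated aminolysis of 12 with 14 gives 1-[(2R,5R)-2,5-dimethylpyrrolidin-1-yl]-2-methoxypent-4-en-1-one F5. Catalytic hydrosilylation of F5 with IrCl(CO)(PPh3)2 and 1,1,3,3-tetramethyldisiloxane (toluene, rt) gives the N,O-silyl acetal, which loses silanol to give enamine 15; the route is rejoined at 15.

Step 4. What may go wrong: double addition or retro-Claisen opening on work-up, and incomplete or endocyclic dehydration of the hemiketal. The fallback sets out from lactone 5. Reduction with iBu2AlH (CH2Cl2, −78 °C) gives (4R,5R)-5-(3,4-dimethoxyphenyl)-4-methyloxolan-2-ol F6. Ohira–Bestmann homologation (dimethyl (1-diazo-2-oxopropyl)phosphonate, K2CO3, MeOH) gives (1R,2R)-1-(3,4-dimethoxyphenyl)-2-methylpent-4-yn-1-ol F7. 5-exo-dig oxypalladation and methoxycarbonylation of F7 (PdCl2(MeCN)2 cat., p-benzoquinone, CO, MeOH, 0 °C) gives the (E)-isomer of 8; the route is rejoined at 8.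

Further compounds
F1 | step 9 | (2R,3R)-2-(3,4-dimethoxyphenyl)-4-(1-methoxybut-3-en-1-yl)-3-methyl-2,3,3a,4-tetrahydro-6H-furo[3,2-c]pyran-6-one (isomer mixture at the new centres) | O=C1C=C2O[C@@H](c3ccc(OC)c(OC)c3)[C@H](C)C2C(C(OC)CC=C)O1
F2 | step 9 | 2-[(4R,5R)-5-(3,4-dimethoxyphenyl)-3-(2-methoxypent-4-en-1-ylidene)-4-methyloxolan-2-ylidene]acetic acid (alkene isomers) | OC(=O)C=C1O[C@@H](c2ccc(OC)c(OC)c2)[C@@H](C1=CC(OC)CC=C)C
F3 | step 9 | 2-[(4R,5R)-5-(3,4-dimethoxyphenyl)-3-(2-methoxypenta-1,4-dien-1-yl)-4-methyl-4,5-dihydrofuran-2-yl]ethen-1-one | O=C=CC1=C(C=C(OC)CC=C)[C@@H](C)[C@H](c2ccc(OC)c(OC)c2)O1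
F4 | step 9 | (2R,3R,5R)-2-(3,4-dimethoxyphenyl)-5-methoxy-3-methyl-5-(prop-2-en-1-yl)-2,3-dihydro-1-benzofuran-6(5H)-one | C=CC[C@@]1(OC)C=C2C(=CC1=O)O[C@@H](c1ccc(OC)c(OC)c1)[C@@H]2C
F5 | step 8 | 1-[(2R,5R)-2,5-dimethylpyrrolidin-1-yl]-2-methoxypent-4-en-1-one | C=CCC(OC)C(=O)N1[C@H](C)CC[C@H]1C
F6 | step 4 | (4R,5R)-5-(3,4-dimethoxyphenyl)-4-methyloxolan-2-ol | OC1O[C@@H](c2ccc(OC)c(OC)c2)[C@@H](C1)C
F7 | step 4 | (1R,2R)-1-(3,4-dimethoxyphenyl)-2-methylpent-4-yn-1-ol | O[C@@H](c1ccc(OC)c(OC)c1)[C@@H](CC#C)C
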